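The two bonds cut are C4–C5 (ring A) and C6–C7 (ring B), on either side of the C6 carbinol carbon. The feature used is that C6 lies between C5, which is attached to the quaternary C4 of ring A, and C7, which leads on to C8 and C17 in ring B. Masked as the enol silane C5=C6–O, this unit first lends C5 as a nucleophile to a C4 cation; the aldehyde that results then offers C6 as an electrophile to C7. One Lewis-acid operation therefore closes both rings and sets C5 and C6. The precursor is an acyclic tertiary chloride with C9 and C10 fixed by an enantioselective Ireland–Claisen rearrangement, an aldehyde enol silane and a C17-silylated isopropenyl (allylsilane) group.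

Key step: step 9

Remark 1 (numbering): labdane numbering is used for all locants; the target is the (5R,6R,8S,9S,10R) enantiomer with both hydroxyls equatorial and C17 axial.
Remark 2 (assumption): the (S,S)-configured bromoborane controller, (4S,5S)-2-bromo-1,3-bis{[3,5-bis(trifluoromethyl)phenyl]sulfonyl}-4,5-diphenyl-1,3,2-diazaborolidine, is assumed to give the (2S,3R) acid; if the first run shows the opposite sense, the equally available (R,R) antipode is used instead.
Remark 3 (precursor design): C17 carries SiMe3 because a concerted type 2 carbonyl-ene closure of a bare isopropenyl group through a chair must hold the carbonyl oxygen axial on the new ring to reach a C17 hydrogen. That site is syn to C20 and to the axial C4 methyl and leads to the C6 epimer. The allylsilane closes ring B without hydrogen transfer and fixes the alkene as C8=C17.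

Step 1
Reactants: 1 δ-valerolactone
Product: 4 TBDPS-protected 5-hydroxypentanoic acid, via sodium 5-hydroxypentanoate 2 (not isolated), via doubly silylated silyl ester 3 (not isolated)
Conditions: NaOH (1 equiv), MeOH/H2O, rt, evaporate; TBDPSCl (2.2 equiv), imidazole, DMF, rt; K2CO3, MeOH/THF/H2O, rt; aq. citric acid
Reagents that add atoms: sodium hydroxide [Na+].[OH-]; tert-butyl(chloro)diphenylsilane CC(C)(C)[Si](Cl)(c1ccccc1)c1ccccc1
Why: Saponification opens the lactone, silylation caps both oxygens, and the much more labile silyl ester is then cleaved selectively by mild carbonate solvolysis (lactone hydrolysis, silyl protection).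

Step 2
Reactants: 4 TBDPS-protected 5-hydroxypentanoic acid, 5 geraniol
Product: 6 geranyl 5-[(tert-butyldiphenylsilyl)oxy]pentanoate
Conditions: DCC, DMAP (cat.), CH2Cl2, 0 °C → rt
Reagents that add atoms: none
Why: Steglich esterification of the primary allylic alcohol proceeds under neutral conditions that leave the E-alkene untouched.

Step 3
Reactants: 6 geranyl 5-[(tert-butyldiphenylsilyl)oxy]pentanoate
Product: 9 (2S,3R)-2-{3-[(tert-butyldiphenylsilyl)oxy]propyl}-3-ethenyl-3,7-dimethyloct-6-enoic acid, via boron enolate 7 (not isolated), via boron carboxylate 8 (not isolated)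
Conditions: (S,S)-bromoborane controller of remark 2 (1.2 equiv), iPr2NEt, CH2Cl2, −78 °C, then −20 → 4 °C; aq. work-up, sulfonamide recovered
Reagents that add atoms: none
Why: Enantioselective Ireland–Claisen rearrangement: enolisation with the hindered amine in CH2Cl2 should give the boron enolate with the alkyl chain cis to O–B, and the chair transition state on the E-alkene (homoprenyl equatorial, methyl axial), with one enolate face shielded by the C2-symmetric controller, sets C9 and C10 together.

Step 4
Reactants: 9 (2S,3R)-2-{3-[(tert-butyldiphenylsilyl)oxy]propyl}-3-ethenyl-3,7-dimethyloct-6-enoic acid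
Product: 12 (3S,4R)-3-{3-[(tert-butyldiphenylsilyl)oxy]propyl}-4-methyl-4-(4-methylpent-3-en-1-yl)oxan-2-one, via bis-boryl adduct 10 (not isolated), via hydroxy acid 11 (not isolated)
Conditions: 9-BBN (2.5 equiv), THF, 0 °C → rt; NaOH, H2O2, 0 °C; acidify; PPTS (cat.), toluene, 50 °C
Reagents that add atoms: hydrogen peroxide OO
Why: One equivalent of 9-BBN is consumed by the acid as an acyloxyborane that is reduced only very slowly, a second hydroborates the monosubstituted vinyl group at its terminus far faster than the trisubstituted alkene, and oxidation followed by acid-catalysed δ-lactonisation (helped by the quaternary centre) ties the new C6 oxygen to C8.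

Step 5
Reactants: 12 (3S,4R)-3-{3-[(tert-butyldiphenylsilyl)oxy]propyl}-4-methyl-4-(4-methylpent-3-en-1-yl)oxan-2-one
Product: 13 (3S,4R)-4-(4-chloro-4-methylpentyl)-3-{3-[(tert-butyldiphenylsilyl)oxy]propyl}-4-methyloxan-2-one
Conditions: HCl (g), CH2Cl2, −30 → 0 °C
Reagents that add atoms: hydrogen chloride Cl
Why: Markovnikov hydrochlorination of the only alkene left gives the tertiary C4 chloride, and the lactone and silyl ether tolerate cold anhydrous HCl.

Step 6
Reactants: 13 (3S,4R)-4-(4-chloro-4-methylpentyl)-3-{3-[(tert-butyldiphenylsilyl)oxy]propyl}-4-methyloxan-2-one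
Product: 15 open-chain C6 alcohol bearing the 2-[(trimethylsilyl)methyl]allyl unit at C9, via bis(silylmethyl) carbinol 14 (not isolated)
Conditions: Me3SiCH2MgCl (5 equiv), CeCl3 (5 equiv), THF, −78 °C → rt; aq. NH4Cl; SiO2, CH2Cl2, rt
Reagents that add atoms: (trimethylsilyl)methylmagnesium chloride C[Si](C)(C)C[Mg]Cl
Why: The weakly basic Me3SiCH2MgCl/CeCl3 reagent adds twice to the lactone carbonyl without enolising C9 or touching the tertiary chloride, and mild acid-induced Peterson elimination of one β-silyl group leaves the 2-substituted allylsilane (C7 as =CH2, C17 as CH2SiMe3) and the free C6 alcohol.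

Step 7
Reactants: 15 open-chain C6 alcohol bearing the 2-[(trimethylsilyl)methyl]allyl unit at C9
Product: 16 open-chain C6 aldehyde
Conditions: Dess–Martin periodinane, NaHCO3, CH2Cl2, 0 °C → rt
Reagents that add atoms: none
Why: Buffered Dess–Martin oxidation stops at the aldehyde and spares the allylsilane, the tertiary chloride and the silyl ether.

Step 8
Reactants: 16 open-chain C6 aldehyde
Product: 17 open-chain chloro enol silane with allylsilane (key-step precursor)
Conditions: Et3N (3 equiv), then TMSOTf (1.3 equiv), Et2O, −78 → 0 °C; pentane, filtration, used crude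
Reagents that add atoms: trimethylsilyl triflate C[Si](C)(C)OS(=O)(=O)C(F)(F)F
Why: Amine-assisted O-silylation (soft enolisation) gives the enol silane; the E isomer is expected because the Z isomer would hold OSiMe3 cis to quaternary C10, and the geometry is erased anyway when C6 returns to a carbonyl.

Step 9
Reactants: 17 open-chain chloro enol silane with allylsilane
Product: 19 (5R,6R,9R,10S)-13-[(tert-butyldiphenylsilyl)oxy]-14,15,16-trinorlabd-8(17)-en-6-ol, via monocyclic C6 aldehyde 18 (not isolated)
Conditions: MeAlCl2 (2.5 equiv), CH2Cl2 (0.02 M), −78 → −40 °C; aq. NaHCO3; K2CO3 (cat.), MeOH, rt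
Reagents that add atoms: none
Why: Proposed new method: MeAlCl2 abstracts the C4 chloride, the tertiary cation is taken at C5 by the enol silane, chloride removes the oxygen-bound silyl group, and the aldehyde left on aluminium is attacked at C6 by C7 of the allylsilane, the C8 cation being discharged by loss of SiMe3 to give C8=C17. The closest known reaction types are the Lewis-acid α-tert-alkylation of silyl enol ethers by tertiary chlorides and the Me2AlCl- or MeAlCl2-promoted intramolecular Hosomi–Sakurai and type 2 carbonyl-ene cyclisations of unsaturated aldehydes; what is new is their union in one pot, with the same carbon unit first nucleophilic and then electrophilic. Ring A closes as a six-membered chair onto the planar C4 cation with the C5=C6 double bond outside the ring (enol-exo), and ring B closes 6-exo-trig at the C6 carbonyl with the C7=C8 double bond inside the ring. C5 is set in the ring A chair, where the large C9 branch on C10 and the C5=C6 unit lie equatorial so that H5 ends anti to C20 (trans fusion); C6 is set in the ring B chair, where the aluminium-bound oxygen takes the equatorial site because an axial oxygen would be syn-axial to C20 and the axial C4 methyl, and no hydrogen transfer forces it axial. The step needs ionisation at C4 before any protonation or activation of the two silyl nucleophiles and needs the aldehyde to appear only after ring A exists; this is secured by the chloride leaving group, by MeAlCl2 acting as proton scavenger and by the aldehyde being generated by the alkylation itself, while attack of the allylsilane on C4 would require an eight-membered ring.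

Step 10
Reactants: 19 (5R,6R,9R,10S)-13-[(tert-butyldiphenylsilyl)oxy]-14,15,16-trinorlabd-8(17)-en-6-ol
Product: 20 (5R,6R,9R,10S)-14,15,16-trinorlabd-8(17)-ene-6,13-diol
Conditions: TBAF, THF, rt
Reagents that add atoms: none
Why: Fluoride cleaves the silyl ether (desilylation), and nothing else in the molecule is fluoride-sensitive.

Step 11
Reactants: 20 (5R,6R,9R,10S)-14,15,16-trinorlabd-8(17)-ene-6,13-diol
Product: 21 (5R,6R,9R,10S)-6-hydroxy-14,15,16-trinorlabd-8(17)-en-13-al
Conditions: TEMPO (cat.), PhI(OAc)2, CH2Cl2, rt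
Reagents that add atoms: none
Why: The oxoammonium oxidant discriminates the unhindered primary C13 alcohol from the hindered secondary C6 alcohol and stops at the aldehyde; at this stage C8 is still an alkene, so no cyclic hemiacetal can form and over-oxidise.

Step 12
Reactants: 21 (5R,6R,9R,10S)-6-hydroxy-14,15,16-trinorlabd-8(17)-en-13-al
Product: 22 (5R,6R,9R,10S)-15,16-dinorlabd-8(17)-en-13-yn-6-ol
Conditions: dimethyl (1-diazo-2-oxopropyl)phosphonate, K2CO3, MeOH, 0 °C → rt
Reagents that add atoms: dimethyl (1-diazo-2-oxopropyl)phosphonate COP(=O)(OC)C(=[N+]=[N-])C(C)=O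
Why: Ohira–Bestmann homologation converts the unbranched aldehyde into the terminal alkyne (C14) under mild carbonate conditions that tolerate the free alcohol and the exocyclic alkene.

Step 13
Reactants: 22 (5R,6R,9R,10S)-15,16-dinorlabd-8(17)-en-13-yn-6-ol
Product: 23 (5R,6R,8S,9S,10R)-8,17-epoxy-15,16-dinorlabd-13-yn-6-ol
Conditions: mCPBA, CH2Cl2/aq. NaHCO3, 0 °C
Reagents that add atoms: 3-chloroperbenzoic acid OOC(=O)c1cccc(Cl)c1
Why: Prilezhaev epoxidation of the electron-rich 1,1-disubstituted alkene (the alkyne is inert) should occur from the face opposite the axial C20 methyl, which places the epoxide oxygen equatorial at C8 and sets that centre.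

Step 14
Reactants: 23 (5R,6R,8S,9S,10R)-8,17-epoxy-15,16-dinorlabd-13-yn-6-ol
Product: 24 (5R,6R,8S,9S,10R)-15,16-dinorlabd-13-yne-6,8-diol
Conditions: LiEt3BH (4 equiv), THF, 0 °C → rt; aq. NH4Cl
Reagents that add atoms: none
Why: Hydride opens the spiro-epoxide by SN2 attack at the unsubstituted C17, so the C8–O bond is untouched and the equatorial tertiary alcohol with axial methyl results.

Step 15
Reactants: 24 (5R,6R,8S,9S,10R)-15,16-dinorlabd-13-yne-6,8-diol
Product: 26 methyl (13E,5R,6R,8S,9S,10R)-6,8-dihydroxylabd-13-en-15-oate, via alkenyldimethylalane 25 (not isolated)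
Conditions: Me3Al (5 equiv), Cp2ZrCl2 (0.5 equiv), CH2Cl2, 0 °C → rt; ClCO2Me (1.5 equiv), 0 °C → rt; 1 M HCl
Reagents that add atoms: trimethylaluminium C[Al](C)C; methyl chloroformate COC(=O)Cl
Why: Negishi carboalumination adds methyl to C13 and aluminium to C14 in a syn fashion, and acylation of the alkenyl–aluminium bond with retention gives the E-enoate, while the two hydroxyls are held in situ as hindered O–AlMe2 groups.

Compound list
1 | δ-valerolactone (oxan-2-one) | O=C1CCCCO1 | starting material
2 | sodium 5-hydroxypentanoate | [Na+].[O-]C(=O)CCCCO | intermediate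
3 | tert-butyldiphenylsilyl 5-[(tert-butyldiphenylsilyl)oxy]pentanoate | CC(C)(C)[Si](c1ccccc1)(c1ccccc1)OCCCCC(=O)O[Si](c1ccccc1)(c1ccccc1)C(C)(C)C | intermediate
4 | 5-[(tert-butyldiphenylsilyl)oxy]pentanoic acid | CC(C)(C)[Si](c1ccccc1)(c1ccccc1)OCCCCC(=O)O | intermediate
5 | geraniol, (2E)-3,7-dimethylocta-2,6-dien-1-ol | CC(C)=CCC/C(C)=C/CO | starting material
6 | geranyl 5-[(tert-butyldiphenylsilyl)oxy]pentanoate | CC(C)(C)[Si](c1ccccc1)(c1ccccc1)OCCCCC(=O)OC/C=C(\C)CCC=C(C)C | intermediate
7 | O-boryl ketene acetal of 6 (alkyl chain cis to O–B; boron in the (4S,5S)-bis-sulfonyl diazaborolidine) | CC(C)(C)[Si](c1ccccc1)(c1ccccc1)OCCC/C=C(/OC/C=C(\C)CCC=C(C)C)OB1N(S(=O)(=O)c2cc(cc(c2)C(F)(F)F)C(F)(F)F)[C@@H](c2ccccc2)[C@H](c2ccccc2)N1S(=O)(=O)c1cc(cc(c1)C(F)(F)F)C(F)(F)F | intermediate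
8 | boron carboxylate of acid 9 (rearranged acyloxy diazaborolidine) | CC(C)(C)[Si](c1ccccc1)(c1ccccc1)OCCC[C@H](C(=O)OB1N(S(=O)(=O)c2cc(cc(c2)C(F)(F)F)C(F)(F)F)[C@@H](c2ccccc2)[C@H](c2ccccc2)N1S(=O)(=O)c1cc(cc(c1)C(F)(F)F)C(F)(F)F)[C@](C)(CCC=C(C)C)C=C | intermediate
9 | (2S,3R)-2-{3-[(tert-butyldiphenylsilyl)oxy]propyl}-3-ethenyl-3,7-dimethyloct-6-enoic acid (C9 S, C10 R) | CC(C)(C)[Si](c1ccccc1)(c1ccccc1)OCCC[C@H](C(=O)O)[C@](C)(CCC=C(C)C)C=C | intermediate
10 | bis-boryl adduct: C6 bonded to 9-BBN boron, carboxyl as acyloxy-9-BBN; configuration at C9 and C10 as in 9 | CC(C)(C)[Si](c1ccccc1)(c1ccccc1)OCCC[C@H](C(=O)OB1C2CCCC1CCC2)[C@](C)(CCC=C(C)C)CCB1C2CCCC1CCC2 | intermediate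
11 | (2S,3R)-2-{3-[(tert-butyldiphenylsilyl)oxy]propyl}-3-(2-hydroxyethyl)-3,7-dimethyloct-6-enoic acid | CC(C)(C)[Si](c1ccccc1)(c1ccccc1)OCCC[C@H](C(=O)O)[C@](C)(CCC=C(C)C)CCO | intermediate
12 | (3S,4R)-3-{3-[(tert-butyldiphenylsilyl)oxy]propyl}-4-methyl-4-(4-methylpent-3-en-1-yl)oxan-2-one | CC(C)(C)[Si](c1ccccc1)(c1ccccc1)OCCC[C@@H]1C(=O)OCC[C@@]1(C)CCC=C(C)C | intermediate
13 | (3S,4R)-4-(4-chloro-4-methylpentyl)-3-{3-[(tert-butyldiphenylsilyl)oxy]propyl}-4-methyloxan-2-one | CC(C)(C)[Si](c1ccccc1)(c1ccccc1)OCCC[C@@H]1C(=O)OCC[C@@]1(C)CCCC(C)(C)Cl | intermediate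
14 | (9S,10R) open-chain diol: C6 primary alcohol and C8 tertiary carbinol bearing two CH2SiMe3 groups; C4 tertiary chloride; C13 silyl ether | CC(C)(C)[Si](c1ccccc1)(c1ccccc1)OCCC[C@H](C(O)(C[Si](C)(C)C)C[Si](C)(C)C)[C@](C)(CCCC(C)(C)Cl)CCO | intermediate
15 | (9S,10R) open-chain C6 alcohol: C9 bears C8(=C7H2)–C17H2SiMe3 and the 3-silyloxypropyl chain; C10 bears methyl, the 4-chloro-4-methylpentyl chain and CH2CH2OH | CC(C)(C)[Si](c1ccccc1)(c1ccccc1)OCCC[C@H](C(=C)C[Si](C)(C)C)[C@](C)(CCCC(C)(C)Cl)CCO | intermediate
16 | (9S,10R) open-chain C6 aldehyde corresponding to 15 | CC(C)(C)[Si](c1ccccc1)(c1ccccc1)OCCC[C@H](C(=C)C[Si](C)(C)C)[C@](C)(CCCC(C)(C)Cl)CC=O | intermediate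
17 | (5E,9S,10S) key-step precursor: C5=C6 trimethylsilyl enol ether, C4 tertiary chloride, C17-silylated isopropenyl group on C9, C13 silyl ether | CC(C)(C)[Si](c1ccccc1)(c1ccccc1)OCCC[C@H](C(=C)C[Si](C)(C)C)[C@](C)(CCCC(C)(C)Cl)/C=C/O[Si](C)(C)C | intermediate
18 | (5R,9S,10S) monocyclic ring A aldehyde: 2,2,6-trimethylcyclohexanecarbaldehyde whose C10 also carries the C9 branch; CHO and C9 branch trans-diequatorial | CC(C)(C)[Si](c1ccccc1)(c1ccccc1)OCCC[C@H](C(=C)C[Si](C)(C)C)[C@]1(C)CCCC(C)(C)[C@H]1C=O | intermediate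
19 | (5R,6R,9R,10S)-13-[(tert-butyldiphenylsilyl)oxy]-14,15,16-trinorlabd-8(17)-en-6-ol (trans-decalin, equatorial 6-OH) | CC(C)(C)[Si](c1ccccc1)(c1ccccc1)OCCC[C@H]1[C@]2(C)CCCC(C)(C)[C@H]2[C@H](O)CC1=C | intermediate
20 | (5R,6R,9R,10S)-14,15,16-trinorlabd-8(17)-ene-6,13-diol | OCCC[C@H]1[C@]2(C)CCCC(C)(C)[C@H]2[C@H](O)CC1=C | intermediate
21 | (5R,6R,9R,10S)-6-hydroxy-14,15,16-trinorlabd-8(17)-en-13-al | O=CCC[C@H]1[C@]2(C)CCCC(C)(C)[C@H]2[C@H](O)CC1=C | intermediate
22 | (5R,6R,9R,10S)-15,16-dinorlabd-8(17)-en-13-yn-6-ol | C#CCC[C@H]1[C@]2(C)CCCC(C)(C)[C@H]2[C@H](O)CC1=C | intermediate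
23 | (5R,6R,8S,9S,10R)-8,17-epoxy-15,16-dinorlabd-13-yn-6-ol (epoxide oxygen equatorial) | C#CCC[C@H]1[C@]2(C)CCCC(C)(C)[C@H]2[C@H](O)C[C@]1(C3)O3 | intermediate
24 | (5R,6R,8S,9S,10R)-15,16-dinorlabd-13-yne-6,8-diol | C#CCC[C@H]1[C@]2(C)CCCC(C)(C)[C@H]2[C@H](O)C[C@]1(C)O | intermediate
25 | (13E) alkenyldimethylalane: AlMe2 on C14 cis to the new C13 methyl, both hydroxyls as O–AlMe2 | C[Al](C)/C=C(\C)CC[C@H]1[C@]2(C)CCCC(C)(C)[C@H]2[C@H](O[Al](C)C)C[C@]1(C)O[Al](C)C | intermediate
26 | methyl (13E,5R,6R,8S,9S,10R)-6,8-dihydroxylabd-13-en-15-oate (CNP0289884.1) | COC(=O)/C=C(\C)CC[C@H]1[C@]2(C)CCCC(C)(C)[C@H]2[C@H](O)C[C@]1(C)O | target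

Total step count: 15. Longest linear sequence: 15 steps (1 → 26).

Steps most likely to fail

Step 9. After ionisation, elimination or methyl transfer at C4 may outrun C–C bond formation, premature loss of the enol silane may let the aldehyde meet the allylsilane before ring A exists, or the facial preference at C6 may be insufficient. The fallback separates the two closures into two individually known reactions. From 17, ZnBr2 (cat.) in CH2Cl2 at 0 °C, a Lewis acid too weak to activate an aldehyde toward an allylsilane, performs only the tert-alkylation of the enol silane, and the ring A aldehyde 18 is isolated. A separate Hosomi–Sakurai cyclisation with BF3·OEt2 in CH2Cl2 at −78 °C then closes ring B and returns to 19. This fallback makes no compound outside the list (none, F0).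

Step 6. The second addition to the hindered carbonyl may stall through enolisation or desilylation of the intermediate α-silyl ketone, leaving a methyl ketone. The fallback builds the allylsilane by cross-coupling. From 13, MeLi (1.1 equiv, THF, −78 °C) gives the open-chain hydroxy methyl ketone F1, which is in equilibrium with its cyclic hemiketal. Et3SiCl/imidazole traps the open form as the keto triethylsilyl ether F2. KN(SiMe3)2 and PhNTf2 at −78 °C give the less substituted enol triflate F3. Kumada coupling with Me3SiCH2MgCl under zerovalent palladium, Pd(PPh3)4, gives the allylsilane triethylsilyl ether F4. Buffered HF·pyridine then removes the triethylsilyl group selectively and returns to 15.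

Step 15. The chloroformate may acylate the C6 O–AlMe2 group, giving a carbonate, or acylation of the alkenyl–aluminium bond may be sluggish in the presence of two aluminium-bound oxygens. The fallback introduces C15 by carbonylation. From 24, the same carboalumination is quenched with I2 to give the (E)-vinyl iodide F5, and PdCl2(PPh3)2-catalysed methoxycarbonylation (CO 1 atm, MeOH, Et3N), which tolerates free hydroxyls, delivers 26.

Further compounds
F0 | step 9 | none | none
F1 | step 6 | (9S,10R) open-chain hydroxy methyl ketone (C8 acetyl, C6 alcohol, C4 chloride) | CC(C)(C)[Si](c1ccccc1)(c1ccccc1)OCCC[C@H](C(C)=O)[C@](C)(CCCC(C)(C)Cl)CCO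
F2 | step 6 | C6 triethylsilyl ether of F1 | CC(C)(C)[Si](c1ccccc1)(c1ccccc1)OCCC[C@H](C(C)=O)[C@](C)(CCCC(C)(C)Cl)CCO[Si](CC)(CC)CC
F3 | step 6 | C8 enol triflate (C7 as =CH2) of F2 | CC(C)(C)[Si](c1ccccc1)(c1ccccc1)OCCC[C@H](C(=C)OS(=O)(=O)C(F)(F)F)[C@](C)(CCCC(C)(C)Cl)CCO[Si](CC)(CC)CC
F4 | step 6 | C6 triethylsilyl ether of allylsilane 15 | CC(C)(C)[Si](c1ccccc1)(c1ccccc1)OCCC[C@H](C(=C)C[Si](C)(C)C)[C@](C)(CCCC(C)(C)Cl)CCO[Si](CC)(CC)CC
F5 | step 15 | (13E,5R,6R,8S,9S,10R)-14-iodo-15-norlabd-13-ene-6,8-diol | I/C=C(\C)CC[C@H]1[C@]2(C)CCCC(C)(C)[C@H]2[C@H](O)C[C@]1(C)O
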